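**Retrosynthetic overview**

1. The target comes from a (2R,3R)-6,3'-di-O-benzyl-5-O-methyl chromanone by one BCl3 operation that cleaves both aryl benzyl ethers and the carbonyl-chelated 5-OMe.
2. Ring C is the only ring made; it is closed last at C4–C4a by intramolecular Friedel–Crafts acylation of a (2R,3R)-3-aryl-3-aryloxy-2-methoxypropanoic acid onto a symmetric ring A ether, so there is no regiochemical choice.
3. The acid comes from oxidative cleavage of a vinyl group; the C2–O1 aryl ether comes from Mitsunobu inversion of a syn benzylic alcohol with 4-(benzyloxy)-3,5-dimethoxyphenol (Dakin oxidation of the aldehyde).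
4. Key C2–C3 bond: ring B aldehyde plus metalated allyl methyl ether, used as its (Z)-γ-methoxyallyl-diisopinocampheylborane. The oxygen-bearing carbon is the nucleophile (a polarity-reversed α-alkoxy carbanion) and bonds to the aldehyde carbon, setting both stereocentres and the 3-OMe in one step.
5. Ring order: rings B and A are bought preformed; ring C is formed last.

Assumption: 3-hydroxy-4,5-dimethoxybenzaldehyde, 4-(benzyloxy)-3,5-dimethoxybenzaldehyde (otherwise one benzylation of syringaldehyde), allyl methyl ether and (+)-B-methoxydiisopinocampheylborane are taken as purchasable.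

**Route**

Step 1
Reactants: 1 3-hydroxy-4,5-dimethoxybenzaldehyde
Product: 2 3-(benzyloxy)-4,5-dimethoxybenzaldehyde
Conditions: BnBr, K2CO3, DMF, 60 °C
Reagents that add atoms: benzyl bromide, BrCc1ccccc1
Why: Williamson ether synthesis on the phenoxide masks the only acidic OH before the organolithium and borane chemistry with a group that the final BCl3 step removes, and no stereocentre is involved.

Step 2
Reactants: 2 3-(benzyloxy)-4,5-dimethoxybenzaldehyde; 3 allyl methyl ether
Product: 8 (1S,2S)-1-[3-(benzyloxy)-4,5-dimethoxyphenyl]-2-methoxybut-3-en-1-ol, via Z-methoxyallyllithium 4 (not isolated), via lithium methoxyborate complex 5 (not isolated), via Z-methoxyallyl diisopinocampheylborane 6 (not isolated), via borinate ester 7 (not isolated)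
Conditions: 3, s-BuLi, THF, −78 °C; (+)-Ipc2BOMe [from (−)-α-pinene]; BF3·OEt2; then 2, −78 °C, 4 h; NaOH, H2O2, 0 °C to rt
Reagents that add atoms: none
Why: Brown asymmetric γ-alkoxyallylboration, in which the oxygen-bearing carbon of metalated allyl methyl ether (an α-alkoxy carbanion of reversed polarity) bonds to the aldehyde carbon through a closed chair transition state, so that the (Z)-allylborane geometry gives the syn pair and the isopinocampheyl groups derived from (−)-α-pinene direct attack to the Re face of the aldehyde, setting C1 (S) and C2 (S) together with the future 3-OMe.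

Step 3
Reactants: 9 4-(benzyloxy)-3,5-dimethoxybenzaldehyde
Product: 11 4-(benzyloxy)-3,5-dimethoxyphenol, via aryl formate 10 (not isolated)
Conditions: mCPBA, CH2Cl2, rt; then K2CO3 (cat.), MeOH, rt
Reagents that add atoms: mCPBA (3-chloroperoxybenzoic acid), OOC(=O)c1cccc(Cl)c1
Why: Dakin-type Baeyer–Villiger oxidation in which the electron-rich aryl group migrates to oxygen, followed by methanolysis of the formate, gives a symmetric phenol whose two ortho positions are identical.

Step 4
Reactants: 8 (1S,2S)-1-[3-(benzyloxy)-4,5-dimethoxyphenyl]-2-methoxybut-3-en-1-ol; 11 4-(benzyloxy)-3,5-dimethoxyphenol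
Product: 12 2-(benzyloxy)-5-{[(1R,2S)-1-[3-(benzyloxy)-4,5-dimethoxyphenyl]-2-methoxybut-3-en-1-yl]oxy}-1,3-dimethoxybenzene
Conditions: PPh3, DIAD, toluene, 0 °C to rt
Reagents that add atoms: none
Why: Mitsunobu etherification, an SN2 displacement of the benzylic oxyphosphonium by the phenoxide with inversion (1S to 1R), converts the syn alcohol into the anti aryl ether that corresponds to the 2,3-trans ring, while the methoxy-bearing carbon is untouched.

Step 5
Reactants: 12 2-(benzyloxy)-5-{[(1R,2S)-1-[3-(benzyloxy)-4,5-dimethoxyphenyl]-2-methoxybut-3-en-1-yl]oxy}-1,3-dimethoxybenzene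
Product: 14 (2R,3R)-3-[3-(benzyloxy)-4,5-dimethoxyphenyl]-3-[4-(benzyloxy)-3,5-dimethoxyphenoxy]-2-methoxypropanal, via vicinal diol 13 (not isolated)
Conditions: OsO4 (2 mol %), NaIO4, 2,6-lutidine, 1,4-dioxane–H2O (3:1), rt; crude used directly
Reagents that add atoms: sodium periodate, [Na+].[O-]I(=O)(=O)=O (terminal oxygen source, delivered through OsO4)
Why: Lemieux–Johnson oxidative cleavage dihydroxylates only the terminal alkene and cleaves the diol under lutidine buffering, leaving both stereocentres spatially unchanged (the methoxy carbon changes from S to R only because the CIP priorities change).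

Step 6
Reactants: 14 (2R,3R)-3-[3-(benzyloxy)-4,5-dimethoxyphenyl]-3-[4-(benzyloxy)-3,5-dimethoxyphenoxy]-2-methoxypropanal
Product: 15 (2R,3R)-3-[3-(benzyloxy)-4,5-dimethoxyphenyl]-3-[4-(benzyloxy)-3,5-dimethoxyphenoxy]-2-methoxypropanoic acid
Conditions: NaClO2, NaH2PO4, 2-methyl-2-butene (large excess), t-BuOH–H2O, 0 °C to rt
Reagents that add atoms: sodium chlorite, [Na+].[O-]Cl=O
Why: Pinnick oxidation is mildly acidic and does not epimerise the α-alkoxy centre or eliminate the β-aryloxy group, and the alkene scavenger keeps hypochlorous acid away from the electron-rich rings.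

Step 7
Reactants: 15 (2R,3R)-3-[3-(benzyloxy)-4,5-dimethoxyphenyl]-3-[4-(benzyloxy)-3,5-dimethoxyphenoxy]-2-methoxypropanoic acid
Product: 17 (2R,3R)-6-(benzyloxy)-2-[3-(benzyloxy)-4,5-dimethoxyphenyl]-3,5,7-trimethoxy-2,3-dihydro-4H-chromen-4-one, via mixed anhydride 16 (not isolated)
Conditions: TFAA (1.5 equiv), CH2Cl2, 0 °C to rt
Reagents that add atoms: none
Why: Intramolecular Friedel–Crafts acylation through the mixed trifluoroacetic anhydride attacks the position ortho to the ether oxygen of the tetra-oxygenated symmetric ring A, closing the six-membered ring C without breaking a bond at C2 or C3, which emerge as the trans (2R,3R) pair.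

Step 8
Reactants: 17 (2R,3R)-6-(benzyloxy)-2-[3-(benzyloxy)-4,5-dimethoxyphenyl]-3,5,7-trimethoxy-2,3-dihydro-4H-chromen-4-one
Product: 18 (2R,3R)-5,6-dihydroxy-2-(3-hydroxy-4,5-dimethoxyphenyl)-3,7-dimethoxy-2,3-dihydro-4H-chromen-4-one
Conditions: BCl3 (1 M in CH2Cl2, 6 equiv), C6HMe5, CH2Cl2, −78 to 0 °C; then MeOH, H2O
Reagents that add atoms: none
Why: Lewis-acid ether cleavage in which BCl3 with pentamethylbenzene as benzyl-cation trap removes both aryl benzyl ethers at low temperature and cleaves the 5-OMe through the six-membered boron chelate with the C4 carbonyl, while the 3-, 7-, 4'- and 5'-methyl ethers lack this activation and the stereocentres are not touched.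

**Compound list**

1 | 3-hydroxy-4,5-dimethoxybenzaldehyde | O=Cc1cc(O)c(OC)c(OC)c1 | starting material
2 | 3-(benzyloxy)-4,5-dimethoxybenzaldehyde | O=Cc1cc(OCc2ccccc2)c(OC)c(OC)c1 | intermediate
3 | allyl methyl ether (3-methoxyprop-1-ene) | COCC=C | starting material
4 | (Z)-3-methoxyallyllithium, formed in the flask | [Li]C/C=C\OC | intermediate
5 | lithium [(Z)-3-methoxyallyl](methoxy)bis(isopinocampheyl)borate, Ipc groups from (−)-α-pinene, formed in the flask | [Li+].CO/C=C\C[B-](OC)([C@H]1C[C@H]2C[C@@H]([C@@H]1C)C2(C)C)[C@H]1C[C@H]2C[C@@H]([C@@H]1C)C2(C)C | intermediate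
6 | [(Z)-3-methoxyallyl]bis(isopinocampheyl)borane, formed in the flask | CO/C=C\CB([C@H]1C[C@H]2C[C@@H]([C@@H]1C)C2(C)C)[C@H]1C[C@H]2C[C@@H]([C@@H]1C)C2(C)C | intermediate
7 | bis(isopinocampheyl)borinate ester of alcohol 8, formed in the flask | C=C[C@H](OC)[C@@H](OB([C@H]1C[C@H]2C[C@@H]([C@@H]1C)C2(C)C)[C@H]1C[C@H]2C[C@@H]([C@@H]1C)C2(C)C)c1cc(OCc2ccccc2)c(OC)c(OC)c1 | intermediate
8 | (1S,2S)-1-[3-(benzyloxy)-4,5-dimethoxyphenyl]-2-methoxybut-3-en-1-ol (syn) | C=C[C@H](OC)[C@@H](O)c1cc(OCc2ccccc2)c(OC)c(OC)c1 | intermediate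
9 | 4-(benzyloxy)-3,5-dimethoxybenzaldehyde | O=Cc1cc(OC)c(OCc2ccccc2)c(OC)c1 | starting material
10 | 4-(benzyloxy)-3,5-dimethoxyphenyl formate, formed in the flask | O=COc1cc(OC)c(OCc2ccccc2)c(OC)c1 | intermediate
11 | 4-(benzyloxy)-3,5-dimethoxyphenol | Oc1cc(OC)c(OCc2ccccc2)c(OC)c1 | intermediate
12 | 2-(benzyloxy)-5-{[(1R,2S)-1-[3-(benzyloxy)-4,5-dimethoxyphenyl]-2-methoxybut-3-en-1-yl]oxy}-1,3-dimethoxybenzene (anti) | C=C[C@H](OC)[C@H](Oc1cc(OC)c(OCc2ccccc2)c(OC)c1)c1cc(OCc2ccccc2)c(OC)c(OC)c1 | intermediate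
13 | (3S,4R)-4-[3-(benzyloxy)-4,5-dimethoxyphenyl]-4-[4-(benzyloxy)-3,5-dimethoxyphenoxy]-3-methoxybutane-1,2-diol, both C2 epimers, formed in the flask | OCC(O)[C@H](OC)[C@H](Oc1cc(OC)c(OCc2ccccc2)c(OC)c1)c1cc(OCc2ccccc2)c(OC)c(OC)c1 | intermediate
14 | (2R,3R)-3-[3-(benzyloxy)-4,5-dimethoxyphenyl]-3-[4-(benzyloxy)-3,5-dimethoxyphenoxy]-2-methoxypropanal | O=C[C@H](OC)[C@H](Oc1cc(OC)c(OCc2ccccc2)c(OC)c1)c1cc(OCc2ccccc2)c(OC)c(OC)c1 | intermediate
15 | (2R,3R)-3-[3-(benzyloxy)-4,5-dimethoxyphenyl]-3-[4-(benzyloxy)-3,5-dimethoxyphenoxy]-2-methoxypropanoic acid | OC(=O)[C@H](OC)[C@H](Oc1cc(OC)c(OCc2ccccc2)c(OC)c1)c1cc(OCc2ccccc2)c(OC)c(OC)c1 | intermediate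
16 | mixed anhydride of acid 15 with trifluoroacetic acid, (2R,3R), formed in the flask | O=C(OC(=O)C(F)(F)F)[C@H](OC)[C@H](Oc1cc(OC)c(OCc2ccccc2)c(OC)c1)c1cc(OCc2ccccc2)c(OC)c(OC)c1 | intermediate
17 | (2R,3R)-6-(benzyloxy)-2-[3-(benzyloxy)-4,5-dimethoxyphenyl]-3,5,7-trimethoxy-2,3-dihydro-4H-chromen-4-one (2,3-trans) | COc1cc2c(c(OC)c1OCc3ccccc3)C(=O)[C@H](OC)[C@@H](c1cc(OCc3ccccc3)c(OC)c(OC)c1)O2 | intermediate
18 | (2R,3R)-5,6-dihydroxy-2-(3-hydroxy-4,5-dimethoxyphenyl)-3,7-dimethoxy-2,3-dihydro-4H-chromen-4-one (CNP0075601.1) | COc1cc2c(c(O)c1O)C(=O)[C@H](OC)[C@@H](c1cc(O)c(OC)c(OC)c1)O2 | target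

**Step count**

Total: 8 steps. Longest linear sequence: 7 steps (steps 1, 2, 4, 5, 6, 7, 8; compounds 1, 2, 8, 12, 14, 15, 17, 18).

**Steps most likely to fail, with fallbacks**

Step 4 (intermolecular Mitsunobu at an electron-rich secondary benzylic carbinol). The risks are elimination to the methoxy diene and partial SN1 leakage that erodes the configuration at C1. The fallback sets out from alcohol 8 and comes back to the route at chromanone 17. Alcohol 8 is silylated (TBSCl, imidazole, DMF) to the silyl ether F1. The vinyl group is cleaved (OsO4, NaIO4, 2,6-lutidine) to the aldehyde F2, which is oxidised (NaClO2, NaH2PO4, 2-methyl-2-butene) to the acid F3. Phenol 11 is C-acylated ortho to its hydroxyl with F3 (TFAA, CH2Cl2, 0 °C) to give the 2-hydroxyaryl ketone F4. Desilylation (TBAF, AcOH, THF) gives the β-hydroxy ketone F5. Ring C is then closed by intramolecular Mitsunobu reaction (PPh3, DIAD, THF, 0 °C), a six-membered closure with inversion at the benzylic carbon, which delivers 17 and bypasses compounds 12 to 16.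

Step 7 (Friedel–Crafts ring closure). The risks are acid-induced ionisation or elimination at the benzylic aryl ether, competing indanone formation on ring B, and trifluoroacetylation of ring A. The fallback sets out from acid 15 and comes back at chromanone 17, replacing the electrophilic acylation with an anionic Parham cyclisation. Acid 15 is esterified (TMSCHN2, MeOH–toluene) to the methyl ester F6. The most electron-rich ring, ring A, is monobrominated ortho to the ether oxygen (NBS, MeCN, −20 °C) to give the aryl bromide F7; competing bromination of ring B is the weak point here. Bromine–lithium exchange (n-BuLi, THF, −100 °C) then lets the aryllithium attack the ester in a six-membered closure to give 17.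

Step 8 (one-pot BCl3 deprotection). The risks are cleavage of the twisted central 4'-OMe of ring B or of the 3-OMe, and Lewis-acid opening at C2 that would erode the stereochemistry. The fallback sets out from 17 and comes back at target 18 in two orthogonal operations. Hydrogenolysis (H2, 10% Pd/C, EtOAc, rt) removes both benzyl groups under neutral conditions to give the 5-O-methyl compound F8. The 5-OMe alone is then cleaved with the mild chelating reagent MgI2 (diethyl etherate, toluene, rt to 50 °C), which acts only on the methoxy group peri to the carbonyl, giving 18.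

**Further compounds**

F1 | step 4 | tert-butyl{[(1S,2S)-1-[3-(benzyloxy)-4,5-dimethoxyphenyl]-2-methoxybut-3-en-1-yl]oxy}dimethylsilane | C=C[C@H](OC)[C@@H](O[Si](C)(C)C(C)(C)C)c1cc(OCc2ccccc2)c(OC)c(OC)c1
F2 | step 4 | (2R,3S)-3-[3-(benzyloxy)-4,5-dimethoxyphenyl]-3-[(tert-butyldimethylsilyl)oxy]-2-methoxypropanal | O=C[C@H](OC)[C@@H](O[Si](C)(C)C(C)(C)C)c1cc(OCc2ccccc2)c(OC)c(OC)c1
F3 | step 4 | (2R,3S)-3-[3-(benzyloxy)-4,5-dimethoxyphenyl]-3-[(tert-butyldimethylsilyl)oxy]-2-methoxypropanoic acid | OC(=O)[C@H](OC)[C@@H](O[Si](C)(C)C(C)(C)C)c1cc(OCc2ccccc2)c(OC)c(OC)c1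
F4 | step 4 | (2R,3S)-1-[3-(benzyloxy)-6-hydroxy-2,4-dimethoxyphenyl]-3-[3-(benzyloxy)-4,5-dimethoxyphenyl]-3-[(tert-butyldimethylsilyl)oxy]-2-methoxypropan-1-one | COc1cc(O)c(c(OC)c1OCc1ccccc1)C(=O)[C@H](OC)[C@@H](O[Si](C)(C)C(C)(C)C)c1cc(OCc2ccccc2)c(OC)c(OC)c1
F5 | step 4 | (2R,3S)-1-[3-(benzyloxy)-6-hydroxy-2,4-dimethoxyphenyl]-3-[3-(benzyloxy)-4,5-dimethoxyphenyl]-3-hydroxy-2-methoxypropan-1-one | COc1cc(O)c(c(OC)c1OCc1ccccc1)C(=O)[C@H](OC)[C@@H](O)c1cc(OCc2ccccc2)c(OC)c(OC)c1
F6 | step 7 | methyl (2R,3R)-3-[3-(benzyloxy)-4,5-dimethoxyphenyl]-3-[4-(benzyloxy)-3,5-dimethoxyphenoxy]-2-methoxypropanoate | COC(=O)[C@H](OC)[C@H](Oc1cc(OC)c(OCc2ccccc2)c(OC)c1)c1cc(OCc2ccccc2)c(OC)c(OC)c1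
F7 | step 7 | methyl (2R,3R)-3-[3-(benzyloxy)-4,5-dimethoxyphenyl]-3-[4-(benzyloxy)-2-bromo-3,5-dimethoxyphenoxy]-2-methoxypropanoate | COC(=O)[C@H](OC)[C@H](Oc1cc(OC)c(OCc2ccccc2)c(OC)c1Br)c1cc(OCc2ccccc2)c(OC)c(OC)c1
F8 | step 8 | (2R,3R)-6-hydroxy-2-(3-hydroxy-4,5-dimethoxyphenyl)-3,5,7-trimethoxy-2,3-dihydro-4H-chromen-4-one | COc1cc2c(c(OC)c1O)C(=O)[C@H](OC)[C@@H](c1cc(O)c(OC)c(OC)c1)O2
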